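The depside ester is disconnected last, into a ring A acid (benzyl ethers, ketone masked as a dioxolane) and a ring B phenol. Ring B is built on one observation: the carboxyl group on C1 and the benzylic carbon on C6 occupy neighbouring ring atoms, with the C2 methoxy group on the other side of C1. A 5-benzyloxy-3-methoxybenzyne, set free by fluoride from an ortho-silyl aryl triflate, should insert into a C–C bond of dibenzyl malonate and so attach the C1 ester and the C6 acetate arm in one operation, the methoxy group fixing the orientation. Acylation and decarboxylation then convert the acetate arm into the 2-oxoheptyl chain.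

Key step: step 5

Remark: the target has no stereocentre; species formed only by deprotonation (aryllithiums, enolates, phenoxides) are treated as forms of their parent compounds and carry no number; the β-keto ester made in step 6 is racemic and loses its stereocentre in step 7; methyl orsellinate is taken as a purchasable ring A source.

Step 1
Reactants: 1 methoxyhydroquinone (2-methoxybenzene-1,4-diol); 2 benzyl bromide
Product: 3 4-(benzyloxy)-2-methoxyphenol
Conditions: BnBr (1.0 equiv), K2CO3 (1.0 equiv), acetone, 50 °C, N2
Reagents that add atoms: none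
Why: Williamson ether synthesis with limiting base and halide should alkylate the C4 hydroxyl, which is less hindered and more acidic than the C1 hydroxyl that is flanked by and hydrogen-bonded to the methoxy group.

Step 2
Reactants: 3 4-(benzyloxy)-2-methoxyphenol
Product: 4 4-(benzyloxy)-2-methoxyphenyl isopropylcarbamate
Conditions: i-PrNCO, Et3N (cat.), CH2Cl2, rt
Reagents that add atoms: isopropyl isocyanate, CC(C)N=C=O
Why: Amine-catalysed addition of a phenol to an isocyanate (carbamoylation) is a clean addition and installs a removable ortho-directing group on the C1 oxygen.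

Step 3
Reactants: 4 4-(benzyloxy)-2-methoxyphenyl isopropylcarbamate
Product: 7 4-(benzyloxy)-2-methoxy-6-(trimethylsilyl)phenyl isopropylcarbamate, via N-silyl carbamate 5 (not isolated), via C-silylated N-silyl carbamate 6 (not isolated)
Conditions: TBSOTf, TMEDA, Et2O, 0 °C → rt; n-BuLi (2 equiv), TMEDA, −78 °C; TMSCl, −78 °C → rt; aq. NaHSO4
Reagents that add atoms: chlorotrimethylsilane, C[Si](C)(C)Cl; tert-butyldimethylsilyl triflate, CC(C)(C)[Si](C)(C)OS(=O)(=O)C(F)(F)F (its silyl group stays only in 5 and 6)
Why: Directed ortho-metalation: once the N–H is silylated in the flask the carbamate is the strongest directing group on the ring and has a single free ortho position (C6), so coordination-assisted deprotonation there at −78 °C should outrun lithiation between the two ethers or at the benzylic CH2, and the aryllithium is silylated before the acidic work-up removes the N-silyl group.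

Step 4
Reactants: 7 4-(benzyloxy)-2-methoxy-6-(trimethylsilyl)phenyl isopropylcarbamate
Product: 9 4-(benzyloxy)-2-methoxy-6-(trimethylsilyl)phenyl trifluoromethanesulfonate, via silyl phenol 8 (not isolated)
Conditions: DBU, Et2NH, MeCN, 40 °C; then PhNTf2, rt
Reagents that add atoms: N-phenylbis(trifluoromethanesulfonimide), O=S(=O)(N(c1ccccc1)S(=O)(=O)C(F)(F)F)C(F)(F)F
Why: Base-induced E1cB cleavage of the N–H carbamate gives the phenoxide and isopropyl isocyanate, which diethylamine traps as a urea, and the phenoxide is then O-triflated in the same flask under conditions that spare the aryl–silicon bond.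

Step 5
Reactants: 9 4-(benzyloxy)-2-methoxy-6-(trimethylsilyl)phenyl trifluoromethanesulfonate; 10 dibenzyl malonate
Product: 12 benzyl 4-(benzyloxy)-2-[2-(benzyloxy)-2-oxoethyl]-6-methoxybenzoate, via 5-(benzyloxy)-3-methoxybenzyne 11 (not isolated)
Conditions: CsF (3 equiv), 10 (1.5 equiv), MeCN, 80 °C
Reagents that add atoms: none
Why: Fluoride attack on silicon with loss of triflate gives aryne 11, and the caesium enolate of 10 adds to the aryne carbon that carried silicon, remote from the methoxy group. The resulting aryl anion, sited next to the methoxy oxygen, attacks one ester carbonyl (4-exo-trig) to give a benzocyclobutenoxide that fragments in retro-aldol fashion to the arylacetate enolate, protonated on work-up, so that the aryne ends up inserted into a C–C bond of the malonate. The closest known reaction type is the fluoride-triggered acyl-alkylation of arynes with malonates and β-keto esters, which has been run on 3-alkoxy and 3,5-dialkoxy arynes. The four-membered ring is transient, no ring is retained and no stereocentre is formed. The step needs regioselective addition to the unsymmetrical aryne, which the methoxy group ortho to the triflate carbon secures through its inductive pull and the distortion it imposes on the triple bond. It also needs ring closure of the aryl anion to beat protonation, which the dry aprotic medium, the unhindered benzyl ester and the proximity of the carbonyl favour.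

Step 6
Reactants: 12 benzyl 4-(benzyloxy)-2-[2-(benzyloxy)-2-oxoethyl]-6-methoxybenzoate; 13 hexanoyl chloride
Product: 14 benzyl 4-(benzyloxy)-2-[1-(benzyloxy)-1,3-dioxooctan-2-yl]-6-methoxybenzoate (racemic, keto and enol forms)
Conditions: LiN(SiMe3)2 (2.1 equiv), THF, −78 °C; 13 (1.1 equiv), −78 °C; AcOH, −78 °C
Reagents that add atoms: none
Why: C-Acylation of an ester enolate with an acid chloride (crossed Claisen type): the only acidic C–H is the benzylic CH2 of the acetate arm, the second equivalent of base holds the more acidic β-keto ester as its enolate, and the cold acidic quench should prevent that enolate from closing onto the hindered benzoate.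

Step 7
Reactants: 14 benzyl 4-(benzyloxy)-2-[1-(benzyloxy)-1,3-dioxooctan-2-yl]-6-methoxybenzoate
Product: 16 4-hydroxy-2-methoxy-6-(2-oxoheptyl)benzoic acid, via keto diacid 15 (not isolated)
Conditions: H2 (1 atm), 10% Pd/C, EtOAc, rt; filter; 50 °C
Reagents that add atoms: none
Why: Hydrogenolysis over Pd/C cleaves all three benzyl–oxygen bonds and the β-keto acid so formed should lose CO2 on gentle warming (decarboxylation), while the dialkyl ketone and the aromatic acid are untouched.

Step 8
Reactants: 16 4-hydroxy-2-methoxy-6-(2-oxoheptyl)benzoic acid; 2 benzyl bromide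
Product: 17 benzyl 4-hydroxy-2-methoxy-6-(2-oxoheptyl)benzoate
Conditions: BnBr (1.05 equiv), KHCO3, DMF, rt
Reagents that add atoms: none
Why: Carboxylate O-alkylation: hydrogen carbonate deprotonates only the carboxylic acid, so benzyl bromide should esterify it by SN2 and leave the less acidic phenol and the ketone alone.

Step 9
Reactants: 18 methyl orsellinate (methyl 2,4-dihydroxy-6-methylbenzoate); 2 benzyl bromide
Product: 19 methyl 2,4-bis(benzyloxy)-6-methylbenzoate
Conditions: BnBr (2.5 equiv), K2CO3 (3 equiv), DMF, 60 °C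
Reagents that add atoms: benzyl bromide (second equivalent; one benzyl group goes onto each of the two phenolic oxygens), BrCc1ccccc1
Why: Twofold Williamson ether synthesis: with excess halide and carbonate in DMF each phenoxide should be benzylated in turn, the free C4 hydroxyl first and the ester-chelated C2 hydroxyl on continued heating, so that two equivalents of benzyl bromide are consumed.

Step 10
Reactants: 13 hexanoyl chloride
Product: 20 N-methoxy-N-methylhexanamide
Conditions: MeNHOMe·HCl, pyridine, CH2Cl2, 0 °C → rt
Reagents that add atoms: N,O-dimethylhydroxylamine hydrochloride, CNOC.Cl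
Why: N-Acylation of an amine by an acid chloride gives the Weinreb amide needed for controlled ketone formation.

Step 11
Reactants: 19 methyl 2,4-bis(benzyloxy)-6-methylbenzoate; 20 N-methoxy-N-methylhexanamide
Product: 21 methyl 2,4-bis(benzyloxy)-6-(2-oxoheptyl)benzoate
Conditions: LiN(i-Pr)2 (2 equiv), THF, −78 °C; 20, −78 °C; AcOH
Reagents that add atoms: none
Why: Lateral (benzylic) lithiation of an ortho-toluate followed by Weinreb ketone synthesis, in which the chelated tetrahedral adduct blocks over-addition and releases the ketone only on quench.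

Step 12
Reactants: 21 methyl 2,4-bis(benzyloxy)-6-(2-oxoheptyl)benzoate
Product: 22 methyl 2,4-bis(benzyloxy)-6-[(2-pentyl-1,3-dioxolan-2-yl)methyl]benzoate
Conditions: Me3SiOCH2CH2OSiMe3, Me3SiOTf (cat.), CH2Cl2, −78 → −20 °C; pyridine
Reagents that add atoms: 1,2-bis(trimethylsilyloxy)ethane, C[Si](C)(C)OCCO[Si](C)(C)C
Why: Noyori ketalisation is aprotic and cold, so the ketone should be converted into its dioxolane without acid-promoted enol lactonisation onto the neighbouring ester.

Step 13
Reactants: 22 methyl 2,4-bis(benzyloxy)-6-[(2-pentyl-1,3-dioxolan-2-yl)methyl]benzoate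
Product: 23 2,4-bis(benzyloxy)-6-[(2-pentyl-1,3-dioxolan-2-yl)methyl]benzoic acid
Conditions: KOH, DMSO/H2O, 90 °C; cold aq. KHSO4 to pH 4
Reagents that add atoms: potassium hydroxide, [K+].[OH-]
Why: Saponification of a di-ortho-substituted benzoate needs hot hydroxide in aqueous DMSO, to which the dioxolane and the benzyl ethers are inert, and the ketal should survive because acidification is stopped at pH 4 in the cold.

Step 14
Reactants: 23 2,4-bis(benzyloxy)-6-[(2-pentyl-1,3-dioxolan-2-yl)methyl]benzoic acid; 17 benzyl 4-hydroxy-2-methoxy-6-(2-oxoheptyl)benzoate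
Product: 24 benzyl 4-({2,4-bis(benzyloxy)-6-[(2-pentyl-1,3-dioxolan-2-yl)methyl]benzoyl}oxy)-2-methoxy-6-(2-oxoheptyl)benzoate
Conditions: DCC, 4-(dimethylamino)pyridine (0.2 equiv), CH2Cl2, 0 °C → rt
Reagents that add atoms: none
Why: Steglich esterification (carbodiimide activation with acyl transfer through the acylpyridinium) is an established way to join hindered benzyl-protected benzoic acids to phenols, and with the ring A ketone held as a dioxolane the activated acid cannot close to an isocoumarin.

Step 15
Reactants: 24 benzyl 4-({2,4-bis(benzyloxy)-6-[(2-pentyl-1,3-dioxolan-2-yl)methyl]benzoyl}oxy)-2-methoxy-6-(2-oxoheptyl)benzoate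
Product: 25 benzyl 4-{[2,4-bis(benzyloxy)-6-(2-oxoheptyl)benzoyl]oxy}-2-methoxy-6-(2-oxoheptyl)benzoate
Conditions: 1 M HCl, THF, rt
Reagents that add atoms: water, O
Why: Acid-catalysed ketal hydrolysis in aqueous THF at room temperature should free the ring A ketone, while the aryl benzoate, the benzyl ester and the benzyl ethers are stable to dilute acid.

Step 16
Reactants: 25 benzyl 4-{[2,4-bis(benzyloxy)-6-(2-oxoheptyl)benzoyl]oxy}-2-methoxy-6-(2-oxoheptyl)benzoate
Product: 26 arthonioic acid, 4-{[2,4-dihydroxy-6-(2-oxoheptyl)benzoyl]oxy}-2-methoxy-6-(2-oxoheptyl)benzoic acid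
Conditions: H2 (1 atm), 10% Pd/C, EtOAc, rt
Reagents that add atoms: none
Why: Hydrogenolysis over Pd/C removes the two benzyl ethers and the benzyl ester under neutral conditions that should leave the depside ester and both dialkyl ketones intact.

Compound list
1 | methoxyhydroquinone (2-methoxybenzene-1,4-diol) | COc1cc(O)ccc1O | starting material
2 | benzyl bromide | BrCc1ccccc1 | starting material
3 | 4-(benzyloxy)-2-methoxyphenol | COc1cc(OCc2ccccc2)ccc1O | intermediate
4 | 4-(benzyloxy)-2-methoxyphenyl isopropylcarbamate | COc1cc(OCc2ccccc2)ccc1OC(=O)NC(C)C | intermediate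
5 | 4-(benzyloxy)-2-methoxyphenyl N-(tert-butyldimethylsilyl)-N-isopropylcarbamate | COc1cc(OCc2ccccc2)ccc1OC(=O)N(C(C)C)[Si](C)(C)C(C)(C)C | intermediate
6 | 4-(benzyloxy)-2-methoxy-6-(trimethylsilyl)phenyl N-(tert-butyldimethylsilyl)-N-isopropylcarbamate | COc1cc(OCc2ccccc2)cc([Si](C)(C)C)c1OC(=O)N(C(C)C)[Si](C)(C)C(C)(C)C | intermediate
7 | 4-(benzyloxy)-2-methoxy-6-(trimethylsilyl)phenyl isopropylcarbamate | COc1cc(OCc2ccccc2)cc([Si](C)(C)C)c1OC(=O)NC(C)C | intermediate
8 | 4-(benzyloxy)-2-methoxy-6-(trimethylsilyl)phenol | COc1cc(OCc2ccccc2)cc([Si](C)(C)C)c1O | intermediate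
9 | 4-(benzyloxy)-2-methoxy-6-(trimethylsilyl)phenyl trifluoromethanesulfonate | COc1cc(OCc2ccccc2)cc([Si](C)(C)C)c1OS(=O)(=O)C(F)(F)F | intermediate
10 | dibenzyl malonate | O=C(CC(=O)OCc1ccccc1)OCc1ccccc1 | starting material
11 | 5-(benzyloxy)-3-methoxybenzyne | COC1=CC(OCc2ccccc2)=CC#C1 | intermediate
12 | benzyl 4-(benzyloxy)-2-[2-(benzyloxy)-2-oxoethyl]-6-methoxybenzoate | COc1cc(OCc2ccccc2)cc(CC(=O)OCc2ccccc2)c1C(=O)OCc1ccccc1 | intermediate
13 | hexanoyl chloride | CCCCCC(Cl)=O | starting material
14 | benzyl 4-(benzyloxy)-2-[1-(benzyloxy)-1,3-dioxooctan-2-yl]-6-methoxybenzoate (racemic) | CCCCCC(=O)C(C(=O)OCc1ccccc1)c1cc(OCc2ccccc2)cc(OC)c1C(=O)OCc1ccccc1 | intermediate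
15 | 2-(1-carboxy-2-oxoheptyl)-4-hydroxy-6-methoxybenzoic acid (racemic) | CCCCCC(=O)C(C(=O)O)c1cc(O)cc(OC)c1C(=O)O | intermediate
16 | 4-hydroxy-2-methoxy-6-(2-oxoheptyl)benzoic acid | CCCCCC(=O)Cc1cc(O)cc(OC)c1C(=O)O | intermediate
17 | benzyl 4-hydroxy-2-methoxy-6-(2-oxoheptyl)benzoate | CCCCCC(=O)Cc1cc(O)cc(OC)c1C(=O)OCc1ccccc1 | intermediate
18 | methyl orsellinate (methyl 2,4-dihydroxy-6-methylbenzoate) | COC(=O)c1c(C)cc(O)cc1O | starting material
19 | methyl 2,4-bis(benzyloxy)-6-methylbenzoate | COC(=O)c1c(C)cc(OCc2ccccc2)cc1OCc1ccccc1 | intermediate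
20 | N-methoxy-N-methylhexanamide | CCCCCC(=O)N(C)OC | intermediate
21 | methyl 2,4-bis(benzyloxy)-6-(2-oxoheptyl)benzoate | CCCCCC(=O)Cc1cc(OCc2ccccc2)cc(OCc2ccccc2)c1C(=O)OC | intermediate
22 | methyl 2,4-bis(benzyloxy)-6-[(2-pentyl-1,3-dioxolan-2-yl)methyl]benzoate | CCCCCC1(Cc2cc(OCc3ccccc3)cc(OCc3ccccc3)c2C(=O)OC)OCCO1 | intermediate
23 | 2,4-bis(benzyloxy)-6-[(2-pentyl-1,3-dioxolan-2-yl)methyl]benzoic acid | CCCCCC1(Cc2cc(OCc3ccccc3)cc(OCc3ccccc3)c2C(=O)O)OCCO1 | intermediate
24 | benzyl 4-({2,4-bis(benzyloxy)-6-[(2-pentyl-1,3-dioxolan-2-yl)methyl]benzoyl}oxy)-2-methoxy-6-(2-oxoheptyl)benzoate | CCCCCC(=O)Cc1cc(OC(=O)c2c(CC3(CCCCC)OCCO3)cc(OCc3ccccc3)cc2OCc2ccccc2)cc(OC)c1C(=O)OCc1ccccc1 | intermediate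
25 | benzyl 4-{[2,4-bis(benzyloxy)-6-(2-oxoheptyl)benzoyl]oxy}-2-methoxy-6-(2-oxoheptyl)benzoate | CCCCCC(=O)Cc1cc(OCc2ccccc2)cc(OCc2ccccc2)c1C(=O)Oc1cc(CC(=O)CCCCC)c(C(=O)OCc2ccccc2)c(OC)c1 | intermediate
26 | arthonioic acid | CCCCCC(=O)Cc1cc(O)cc(O)c1C(=O)Oc1cc(CC(=O)CCCCC)c(C(=O)O)c(OC)c1 | target

Total step count: 16 steps.
Longest linear sequence: 11 steps (steps 1 to 8, then 14 to 16).

Steps most likely to fail

1. Step 5 (key step). The aryl anion may be protonated before it closes onto the ester, which would stop the sequence at simple α-arylation of the malonate. The product enolate may also be arylated a second time, and some addition at the aryne carbon next to the methoxy group would erode the regiochemistry. Fallback: ring B is built by lateral lithiation in place of aryne chemistry, setting out from 18. Benzylation with one equivalent of BnBr (K2CO3, acetone) should take the non-chelated C4 hydroxyl and give methyl 4-(benzyloxy)-2-hydroxy-6-methylbenzoate F1. Methylation of the chelated hydroxyl (MeI, K2CO3, DMF, 60 °C) should give methyl 4-(benzyloxy)-2-methoxy-6-methylbenzoate F2. Benzylic lithiation with LiN(i-Pr)2 at −78 °C and acylation with 20 should give methyl 4-(benzyloxy)-2-methoxy-6-(2-oxoheptyl)benzoate F3. Saponification (KOH, DMSO/H2O, 90 °C) should give 4-(benzyloxy)-2-methoxy-6-(2-oxoheptyl)benzoic acid F4, and hydrogenolysis (H2, 10% Pd/C, EtOAc) brings the material back to the route at 16.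

2. Step 3. Deprotonation may occur at the ring position between the two ether oxygens or at the benzylic CH2 of the benzyl ether (with subsequent Wittig rearrangement), and the lithiated carbamate may undergo anionic ortho-Fries migration if it warms before silylation. Fallback: the silicon is delivered by halogen–metal exchange in place of directed metalation, setting out from 3. Amine-mediated ortho-bromination of the phenol (NBS, i-Pr2NH (cat.), CH2Cl2, 0 °C) should give 4-(benzyloxy)-2-bromo-6-methoxyphenol F5. O-Silylation (HN(SiMe3)2, THF, reflux) should give [4-(benzyloxy)-2-bromo-6-methoxyphenoxy]trimethylsilane F6. Treatment with n-BuLi in THF at −78 °C should bring about bromine–lithium exchange and a retro-Brook shift of silicon from oxygen to carbon, giving the lithium salt of 8, and Tf2O added to the same flask should triflate it, so that the fallback rejoins the route at 9 and bypasses steps 2 to 4.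

3. Step 6. The enolate may be acylated on oxygen, the excess amide base may convert the acid chloride into a ketene, and the product enolate may lactonise onto the ortho benzoate with loss of benzyl alcohol. Fallback: the ketone is made by adding a pentyl nucleophile to an acyl electrophile in place of enolate acylation, setting out from 12. Selective saponification of the unhindered aliphatic benzyl ester (LiOH, THF/H2O, 0 °C) should give {5-(benzyloxy)-2-[(benzyloxy)carbonyl]-3-methoxyphenyl}acetic acid F7. Amide formation (MeNHOMe·HCl, EDC·HCl, Et3N, CH2Cl2) should give benzyl 4-(benzyloxy)-2-methoxy-6-{2-[methoxy(methyl)amino]-2-oxoethyl}benzoate F8. Addition of n-C5H11MgBr (THF, −20 °C) should give benzyl 4-(benzyloxy)-2-methoxy-6-(2-oxoheptyl)benzoate F9, and hydrogenolysis (H2, 10% Pd/C, EtOAc) brings the material back to the route at 16.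

Further compounds
F1 | step 5 | methyl 4-(benzyloxy)-2-hydroxy-6-methylbenzoate | COC(=O)c1c(C)cc(OCc2ccccc2)cc1O
F2 | step 5 | methyl 4-(benzyloxy)-2-methoxy-6-methylbenzoate | COC(=O)c1c(C)cc(OCc2ccccc2)cc1OC
F3 | step 5 | methyl 4-(benzyloxy)-2-methoxy-6-(2-oxoheptyl)benzoate | CCCCCC(=O)Cc1cc(OCc2ccccc2)cc(OC)c1C(=O)OC
F4 | step 5 | 4-(benzyloxy)-2-methoxy-6-(2-oxoheptyl)benzoic acid | CCCCCC(=O)Cc1cc(OCc2ccccc2)cc(OC)c1C(=O)O
F5 | step 3 | 4-(benzyloxy)-2-bromo-6-methoxyphenol | COc1cc(OCc2ccccc2)cc(Br)c1O
F6 | step 3 | [4-(benzyloxy)-2-bromo-6-methoxyphenoxy]trimethylsilane | COc1cc(OCc2ccccc2)cc(Br)c1O[Si](C)(C)C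
F7 | step 6 | {5-(benzyloxy)-2-[(benzyloxy)carbonyl]-3-methoxyphenyl}acetic acid | COc1cc(OCc2ccccc2)cc(CC(=O)O)c1C(=O)OCc1ccccc1
F8 | step 6 | benzyl 4-(benzyloxy)-2-methoxy-6-{2-[methoxy(methyl)amino]-2-oxoethyl}benzoate | COc1cc(OCc2ccccc2)cc(CC(=O)N(C)OC)c1C(=O)OCc1ccccc1
F9 | step 6 | benzyl 4-(benzyloxy)-2-methoxy-6-(2-oxoheptyl)benzoate | CCCCCC(=O)Cc1cc(OCc2ccccc2)cc(OC)c1C(=O)OCc1ccccc1
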